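**Retrosynthetic overview**
- Teferin 12 ⇐ diol 10 + vanillic acid 11 by Mitsunobu esterification with inversion; 10 ⇐ dienol 8 by hydroxyl-directed epoxidation and radical reductive opening, which sets the ring-fusion hydrogen.
- 8 ⇐ monocyclic alkenyl triflate ketone 7: the five-membered ring is closed through the C6–C10 bond of the farnesyl skeleton; the isopropyl ketone comes from the terminal epoxide by a 1,2-hydride shift.
- 7 ⇐ cycloheptenone 5 ⇐ (3S,6E)-nerolidol 1: the seven-membered ring is closed through the C1–C7 bond by bromoetherification, elimination and ring-expanding Claisen rearrangement; the C3 carbinol chirality passes to the quaternary carbon.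
- Ring order: seven-membered ring first (C1–C7), five-membered ring second (C6–C10), the two bonds and the order of the presumed cyclase pathway from the nerolidyl chain.

Assumption: natural (+)-(3S,6E)-nerolidol (cabreuva-oil grade, high ee) is the purchased chiral material; "C1–C15" in the text is the farnesyl/nerolidol numbering.

**Step 1**
Reactants: 1 (3S,6E)-nerolidol, (3S,6E)-3,7,11-trimethyldodeca-1,6,10-trien-3-ol
Product: 2 (2S,5R)-5-[(2S)-2,5-dibromo-6-hydroxy-6-methylheptan-2-yl]-2-ethenyl-2-methyloxolane, formed together with its (5S,2'R) anti-adduct diastereomer, each as both epimers at the CHBr carbon (all converge in step 2)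
Conditions: NBS (2.2 equiv), THF–H2O (3:1), 0 °C, dark
Reagents that add atoms: N-bromosuccinimide, O=C1CCC(=O)N1Br; water, O
Why: Bromoetherification and bromohydrin formation under one set of conditions: the tertiary hydroxyl opens the 6,7-bromonium ion in the 5-exo mode with anti addition (so the ring CH–O carbon and the C–Br carbon form as one relative pair on either olefin face), water opens the 10,11-bromonium ion at its tertiary carbon, the monosubstituted vinyl group is too slow to compete, and the C3 stereocentre is untouched.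

**Step 2**
Reactants: 2 (2S,5R)-5-[(2S)-2,5-dibromo-6-hydroxy-6-methylheptan-2-yl]-2-ethenyl-2-methyloxolane (diastereomer mixture)
Product: 5 (2R)-2-[2-(3,3-dimethyloxiran-2-yl)ethyl]-2,5-dimethylcyclohept-4-en-1-one, via bromo epoxide 3 (not isolated), via oxolane enol ether 4 (not isolated)
Conditions: DBU (4 equiv), toluene, 25 → 110 °C; then 175 °C (sealed tube)
Reagents that add atoms: none
Why: DBU closes the bromohydrin to epoxide 3 and then removes HBr by anti E2 elimination toward the ring C–H, which gives from both anti-adducts the same tetrasubstituted enol ether 4 (methyl cis to the ring oxygen), and on heating 4 undergoes the ring-expanding Claisen rearrangement through the transition state on the vinyl-bearing face (the linalool-to-karahanaenone reaction type), so the C1–C7 bond closes the seven-membered ring and the carbinol chirality is transferred to the new quaternary centre as 2R.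

**Step 3**
Reactants: 5 (2R)-2-[2-(3,3-dimethyloxiran-2-yl)ethyl]-2,5-dimethylcyclohept-4-en-1-one
Product: 6 (7R)-7-[2-(3,3-dimethyloxiran-2-yl)ethyl]-4,7-dimethylcyclohepta-1,4-dien-1-yl trifluoromethanesulfonate
Conditions: KN(SiMe3)2, THF, −78 °C; then PhNTf2, −78 → 0 °C
Reagents that add atoms: N-phenylbis(trifluoromethanesulfonimide), O=S(=O)(N(c1ccccc1)S(=O)(=O)C(F)(F)F)C(F)(F)F
Why: Kinetic enolate O-sulfonylation (enol triflate formation): the ketone can enolise only away from the quaternary carbon, so one regioisomer forms and no stereocentre is affected.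

**Step 4**
Reactants: 6 (7R)-7-[2-(3,3-dimethyloxiran-2-yl)ethyl]-4,7-dimethylcyclohepta-1,4-dien-1-yl trifluoromethanesulfonate
Product: 7 (7R)-4,7-dimethyl-7-(4-methyl-3-oxopentyl)cyclohepta-1,4-dien-1-yl trifluoromethanesulfonate
Conditions: BF3·OEt2 (0.2 equiv), CH2Cl2, −78 °C
Reagents that add atoms: none
Why: Meinwald rearrangement: BF3 opens the epoxide at its tertiary carbon and a 1,2-hydride shift gives the isopropyl ketone, the same hydride shift and oxygenation pattern that terminate the biosynthetic cyclisation but carried out before ring closure, with loss of the (mixed) epoxide stereocentre.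

**Step 5**
Reactants: 7 (7R)-4,7-dimethyl-7-(4-methyl-3-oxopentyl)cyclohepta-1,4-dien-1-yl trifluoromethanesulfonate
Product: 8 (3R,8aR)-6,8a-dimethyl-3-(propan-2-yl)-1,2,3,5,8,8a-hexahydroazulen-3-ol
Conditions: CrCl2 (6 equiv), NiCl2 (10 mol %), DMF, 25 → 50 °C
Reagents that add atoms: none
Why: Intramolecular Nozaki–Hiyama–Kishi reaction: nickel-catalysed formation of the alkenylchromium species at the triflate carbon and its addition to the isopropyl ketone close the five-membered ring through the C6–C10 bond while C3a stays trigonal, and the chromium-bridged transition state holds the carbonyl oxygen in the plane of the alkenyl–chromium bond with the isopropyl group pseudo-axial on the face opposite the pseudo-axial angular methyl, which gives the 3R carbinol (hydroxyl cis to the methyl).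

**Step 6**
Reactants: 8 (3R,8aR)-6,8a-dimethyl-3-(propan-2-yl)-1,2,3,5,8,8a-hexahydroazulen-3-ol
Product: 9 (3R,3aS,4R,8aR)-3a,4-epoxy-6,8a-dimethyl-3-(propan-2-yl)-1,2,3,3a,4,5,8,8a-octahydroazulen-3-ol
Conditions: VO(acac)2 (5 mol %), t-BuOOH, CH2Cl2, 0 °C
Reagents that add atoms: tert-butyl hydroperoxide, CC(C)(C)OO
Why: Hydroxyl-directed epoxidation (vanadium/alkyl hydroperoxide, Sharpless–Michaelson type): the tertiary allylic alcohol binds the peroxo-vanadium species, so oxygen is delivered only to the adjacent trisubstituted double bond and on the hydroxyl-bearing face (3aS,4R), the remote trisubstituted olefin being left alone.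

**Step 7**
Reactants: 9 (3R,3aS,4R,8aR)-3a,4-epoxy-6,8a-dimethyl-3-(propan-2-yl)-1,2,3,3a,4,5,8,8a-octahydroazulen-3-ol
Product: 10 (3R,3aS,4R,8aR)-6,8a-dimethyl-3-(propan-2-yl)-1,2,3,3a,4,5,8,8a-octahydroazulene-3,4-diol
Conditions: Cp2TiCl2 (2.5 equiv), Mn dust, 1,4-cyclohexadiene (10 equiv), THF, 25 °C
Reagents that add atoms: none
Why: Nugent–RajanBabu reductive epoxide opening: Cp2TiCl (trivalent titanium, made in the flask) cleaves the C–O bond at the more substituted carbon to the tertiary radical, which takes a hydrogen atom from 1,4-cyclohexadiene on the face opposite to the titanium alkoxide, the tertiary hydroxyl and the angular methyl, giving the trans ring fusion (3aS) and keeping the 4R carbinol.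

**Step 8**
Reactants: 10 (3R,3aS,4R,8aR)-6,8a-dimethyl-3-(propan-2-yl)-1,2,3,3a,4,5,8,8a-octahydroazulene-3,4-diol; 11 vanillic acid (4-hydroxy-3-methoxybenzoic acid)
Product: 12 teferin, [(3R,3aS,4S,8aR)-3-hydroxy-6,8a-dimethyl-3-(propan-2-yl)-1,2,3,3a,4,5,8,8a-octahydroazulen-4-yl] 4-hydroxy-3-methoxybenzoate
Conditions: PPh3, DIAD, toluene–THF, 0 → 25 °C
Reagents that add atoms: none
Why: Mitsunobu esterification: the alkoxyphosphonium ion of the secondary alcohol is displaced by the carboxylate of 11 (far more acidic than its phenol, so no protection is needed) with inversion from 4R to 4S, the tertiary alcohol being inert, which installs the ester and the natural configuration together.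

**Compound list**
1 | (3S,6E)-nerolidol, (3S,6E)-3,7,11-trimethyldodeca-1,6,10-trien-3-ol | C=C[C@@](C)(O)CC/C=C(\C)CCC=C(C)C | starting material
2 | (2S,5R)-5-[(2S)-2,5-dibromo-6-hydroxy-6-methylheptan-2-yl]-2-ethenyl-2-methyloxolane (with its (5S,2'R) diastereomer; CHBr epimers) | C=C[C@]1(C)CC[C@@H](O1)[C@@](C)(Br)CCC(Br)C(C)(C)O | intermediate
3 | (2S,5R)-5-[(2S)-2-bromo-4-(3,3-dimethyloxiran-2-yl)butan-2-yl]-2-ethenyl-2-methyloxolane (with its (5S,2'R) diastereomer; oxirane epimers) | C=C[C@]1(C)CC[C@@H](O1)[C@@](C)(Br)CCC2OC2(C)C | intermediate (not isolated)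
4 | (2S,5E)-5-[4-(3,3-dimethyloxiran-2-yl)butan-2-ylidene]-2-ethenyl-2-methyloxolane (oxirane epimers) | C=C[C@]1(C)CC/C(=C(/C)CCC2OC2(C)C)O1 | intermediate (not isolated)
5 | (2R)-2-[2-(3,3-dimethyloxiran-2-yl)ethyl]-2,5-dimethylcyclohept-4-en-1-one (oxirane epimers) | O=C1CCC(C)=CC[C@@]1(C)CCC2OC2(C)C | intermediate
6 | (7R)-7-[2-(3,3-dimethyloxiran-2-yl)ethyl]-4,7-dimethylcyclohepta-1,4-dien-1-yl trifluoromethanesulfonate (oxirane epimers) | O=S(=O)(OC1=CCC(C)=CC[C@@]1(C)CCC2OC2(C)C)C(F)(F)F | intermediate
7 | (7R)-4,7-dimethyl-7-(4-methyl-3-oxopentyl)cyclohepta-1,4-dien-1-yl trifluoromethanesulfonate | O=S(=O)(OC1=CCC(C)=CC[C@@]1(C)CCC(=O)C(C)C)C(F)(F)F | intermediate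
8 | (3R,8aR)-6,8a-dimethyl-3-(propan-2-yl)-1,2,3,5,8,8a-hexahydroazulen-3-ol | CC1=CC[C@@]2(C)CC[C@@](O)(C(C)C)C2=CC1 | intermediate
9 | (3R,3aS,4R,8aR)-3a,4-epoxy-6,8a-dimethyl-3-(propan-2-yl)-1,2,3,3a,4,5,8,8a-octahydroazulen-3-ol | CC1=CC[C@@]2(C)CC[C@@](O)(C(C)C)[C@]23O[C@@H]3C1 | intermediate
10 | (3R,3aS,4R,8aR)-6,8a-dimethyl-3-(propan-2-yl)-1,2,3,3a,4,5,8,8a-octahydroazulene-3,4-diol (the C4 epimer of jaeschkeanadiol) | CC1=CC[C@@]2(C)CC[C@@](O)(C(C)C)[C@@H]2[C@H](O)C1 | intermediate
11 | vanillic acid, 4-hydroxy-3-methoxybenzoic acid | COc1cc(C(=O)O)ccc1O | starting material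
12 | teferin, [(3R,3aS,4S,8aR)-3-hydroxy-6,8a-dimethyl-3-(propan-2-yl)-1,2,3,3a,4,5,8,8a-octahydroazulen-4-yl] 4-hydroxy-3-methoxybenzoate | COc1cc(C(=O)O[C@H]2CC(C)=CC[C@@]3(C)CC[C@@](O)(C(C)C)[C@H]23)ccc1O | target

**Totals**
Total step count: 8. Longest linear sequence: 8 steps (1 → 12); 11 enters in the last step.

**Steps most likely to fail, with fallbacks**

Step 2. The elimination must go toward the ring C–H rather than toward the methyl or chain CH2, and it must stay a stereospecific anti E2, because the enol ether geometry becomes the configuration of the quaternary carbon; any leakage lowers the ee of 5. The fallback sets out from 2 and comes back at 4. Compound 2 is treated with KOtBu in THF at 0 °C, where the bulky base closes the bromohydrin and is expected to take a methyl hydrogen, giving the methylene allyl ether (2S,5R)-5-[4-(3,3-dimethyloxiran-2-yl)but-1-en-2-yl]-2-ethenyl-2-methyloxolane F1 (and its C5 epimer). KOtBu in DMSO then isomerises this allyl ether to the alkenyl ether through the potassium-chelated cisoid oxyallyl anion, which places the new methyl group cis to the ring oxygen; that is compound 4, which is heated as in step 2 to give 5.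

Step 5. Alkenylchromium additions to ketones are slow, and the facial choice at the new carbinol rests on a transition-state argument only. The fallback sets out from 6 and comes back at 8, and it introduces the isopropyl group last. H5IO6 in aqueous THF cleaves the epoxide of 6 to the aldehyde (7R)-4,7-dimethyl-7-(3-oxopropyl)cyclohepta-1,4-dien-1-yl trifluoromethanesulfonate F2. The same CrCl2/NiCl2 closure, now onto an aldehyde, gives the secondary dienol (8aR)-6,8a-dimethyl-1,2,3,5,8,8a-hexahydroazulen-3-ol F3. MnO2 oxidises it to the dienone (8aR)-6,8a-dimethyl-2,5,8,8a-tetrahydroazulen-3(1H)-one F4. iPrMgCl with CeCl3 at −78 °C then adds 1,2 from the face opposite the pseudo-axial angular methyl to give 8.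

Step 8. The alcohol is a hindered secondary one next to the ring fusion and part of a syn-1,3-diol, so elimination or a cyclic phosphorane may win over substitution. The fallback sets out from 10 and comes back at 12, and it replaces the displacement by oxidation and directed reduction. Buffered Dess–Martin periodinane gives the hydroxy ketone (3R,3aR,8aR)-3-hydroxy-6,8a-dimethyl-3-(propan-2-yl)-2,3,3a,5,8,8a-hexahydroazulen-4(1H)-one F5, kept cold and away from acid or base to avoid conjugation and dehydration. Me4NBH(OAc)3 in MeCN–AcOH at −20 °C (Evans–Saksena reduction) delivers hydride from the boron bound to the tertiary hydroxyl and gives the anti-1,3-diol jaeschkeanadiol, (3R,3aS,4S,8aR)-6,8a-dimethyl-3-(propan-2-yl)-1,2,3,3a,4,5,8,8a-octahydroazulene-3,4-diol F6. Esterification with commercial 4-acetoxy-3-methoxybenzoic acid (DCC, DMAP) gives 4-O-acetylteferin F7, and pyrrolidine in CH2Cl2 at 0 °C removes the aryl acetate to give 12.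

**Further compounds**
F1 | step 2 | (2S,5R)-5-[4-(3,3-dimethyloxiran-2-yl)but-1-en-2-yl]-2-ethenyl-2-methyloxolane (with its C5 epimer) | C=C[C@]1(C)CC[C@@H](O1)C(=C)CCC2OC2(C)C
F2 | step 5 | (7R)-4,7-dimethyl-7-(3-oxopropyl)cyclohepta-1,4-dien-1-yl trifluoromethanesulfonate | O=S(=O)(OC1=CCC(C)=CC[C@@]1(C)CCC=O)C(F)(F)F
F3 | step 5 | (8aR)-6,8a-dimethyl-1,2,3,5,8,8a-hexahydroazulen-3-ol (C3 epimers) | CC1=CC[C@@]2(C)CCC(O)C2=CC1
F4 | step 5 | (8aR)-6,8a-dimethyl-2,5,8,8a-tetrahydroazulen-3(1H)-one | CC1=CC[C@@]2(C)CCC(=O)C2=CC1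
F5 | step 8 | (3R,3aR,8aR)-3-hydroxy-6,8a-dimethyl-3-(propan-2-yl)-2,3,3a,5,8,8a-hexahydroazulen-4(1H)-one | CC1=CC[C@@]2(C)CC[C@@](O)(C(C)C)[C@@H]2C(=O)C1
F6 | step 8 | jaeschkeanadiol, (3R,3aS,4S,8aR)-6,8a-dimethyl-3-(propan-2-yl)-1,2,3,3a,4,5,8,8a-octahydroazulene-3,4-diol | CC1=CC[C@@]2(C)CC[C@@](O)(C(C)C)[C@@H]2[C@@H](O)C1
F7 | step 8 | 4-O-acetylteferin, [(3R,3aS,4S,8aR)-3-hydroxy-6,8a-dimethyl-3-(propan-2-yl)-1,2,3,3a,4,5,8,8a-octahydroazulen-4-yl] 4-acetoxy-3-methoxybenzoate | COc1cc(C(=O)O[C@H]2CC(C)=CC[C@@]3(C)CC[C@@](O)(C(C)C)[C@H]23)ccc1OC(C)=O
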